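**Plan**
Retrosynthesis: the two MOM ethers are removed last; before that, ring C is cut at C3–C4 and at O1–C8a in one operation. This gives a ring B fragment carrying O1–C2–C3 (an O,C-dilithiated 2-iodo-1-arylethanol) and a ring A fragment carrying C4 (methyl 2-fluoro-4,6-bis(methoxymethoxy)benzoate).
Enabling feature: O1 and C3 both sit on C2 (a 1,3-dinucleophile), while C4 and C8a sit 1,3 across C4a of ring A. C8a is ortho to the C4 carbonyl and meta to the oxygenated C5 and C7, so a C8a–F bond becomes SNAr-active as soon as C4 is a ketone.
Forward, ring A: 5-fluororesorcinol is MOM-protected, brominated and carboxylated through the aryllithium.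
Forward, ring B: 4-bromo-2-iodophenol gives the dimethylpyran ring D by propargyl ether Claisen/oxa-6π closure; C8 is then prenylated and C6 chloroacetylated.
Stereochemistry: C2 is set by asymmetric transfer hydrogenation of the aryl chloromethyl ketone; its C–O bond is never broken afterwards, and ring C closes last with retention.

Key step: step 10

Remark: locants O1, C2, C3, C4, C4a, C5 to C8 and C8a are those of the flavanone (ring A benzo, ring C pyranone, ring B the aryl group on C2, ring D its fused dimethylpyran); 5-fluorobenzene-1,3-diol and 4-bromo-2-iodophenol are taken as catalogue compounds.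

**Route**

Step 1
Reactants: 1 5-fluorobenzene-1,3-diol
Product: 2 1-fluoro-3,5-bis(methoxymethoxy)benzene
Conditions: NaH (2.4 equiv), MOMCl (2.4 equiv), DMF, 0 °C to rt
Reagents that add atoms: chloromethyl methyl ether (MOMCl), COCCl
Why: Williamson-type O-alkylation of the bis-phenoxide by the reactive α-chloro ether should give the bis-MOM acetal, a protecting group that tolerates the organolithium steps and is removed by dilute acid at the end.

Step 2
Reactants: 2 1-fluoro-3,5-bis(methoxymethoxy)benzene
Product: 3 2-bromo-1-fluoro-3,5-bis(methoxymethoxy)benzene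
Conditions: NBS (1.0 equiv), MeCN, 0 °C
Reagents that add atoms: N-bromosuccinimide (NBS), O=C1CCC(=O)N1Br
Why: Electrophilic aromatic bromination of the doubly activated ring should take place at C2, which is para to one acetal oxygen and flanked by the small fluorine, in preference to the more crowded C4 between the two acetal oxygens.

Step 3
Reactants: 3 2-bromo-1-fluoro-3,5-bis(methoxymethoxy)benzene, 4 methyl chloroformate
Product: 6 methyl 2-fluoro-4,6-bis(methoxymethoxy)benzoate, via aryllithium 5 (not isolated)
Conditions: n-BuLi (1.05 equiv), THF, −78 °C; then cannulated into 4 (3 equiv), THF, −78 °C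
Reagents that add atoms: none
Why: Bromine–lithium exchange is faster at −78 °C than ortho-deprotonation or loss of LiF to an aryne, and inverse addition of the hindered aryllithium to excess chloroformate (acylation of an organolithium) should stop at the ester.

Step 4
Reactants: 7 4-bromo-2-iodophenol, 8 3-chloro-3-methylbut-1-yne
Product: 9 4-bromo-2-iodo-1-[(2-methylbut-3-yn-2-yl)oxy]benzene
Conditions: K2CO3 (2 equiv), KI (cat.), acetone, reflux
Reagents that add atoms: none
Why: O-alkylation of the phenoxide with the tertiary propargylic chloride (Williamson-type etherification through the zwitterionic allenylidene form of the reagent) should give the 1,1-dimethylpropargyl aryl ether, and copper is left out so that the ortho C–I bond is not engaged.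

Step 5
Reactants: 9 4-bromo-2-iodo-1-[(2-methylbut-3-yn-2-yl)oxy]benzene
Product: 11 6-bromo-8-iodo-2,2-dimethyl-2H-chromene, via allenylphenol 10 (not isolated)
Conditions: PhNEt2, 190 °C
Reagents that add atoms: none
Why: Aromatic propargyl Claisen rearrangement to the only free ortho carbon gives allenylphenol 10 after tautomerisation, and a 1,5-hydrogen shift followed by oxa-6π electrocyclisation should close the 2,2-dimethyl-2H-pyran ring D.

Step 6
Reactants: 11 6-bromo-8-iodo-2,2-dimethyl-2H-chromene, 12 1-bromo-3-methylbut-2-ene (prenyl bromide)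
Product: 15 6-bromo-2,2-dimethyl-8-(3-methylbut-2-en-1-yl)-2H-chromene, via aryllithium 13 (not isolated), via arylcopper 14 (not isolated)
Conditions: n-BuLi (1.0 equiv), THF, −78 °C; CuBr·SMe2 (1.0 equiv), −78 to −40 °C; 12 (1.5 equiv), −78 to 0 °C
Reagents that add atoms: none
Why: Iodine–lithium exchange is far faster than bromine–lithium exchange so that only C8 is metallated, and after transmetallation to copper the aryl group should attack the primary carbon of prenyl bromide (SN2-type allylic substitution of an arylcopper) to give the linear prenyl group.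

Step 7
Reactants: 15 6-bromo-2,2-dimethyl-8-(3-methylbut-2-en-1-yl)-2H-chromene, 16 2-chloro-N-methoxy-N-methylacetamide
Product: 18 2-chloro-1-[2,2-dimethyl-8-(3-methylbut-2-en-1-yl)-2H-chromen-6-yl]ethan-1-one, via aryllithium 17 (not isolated)
Conditions: n-BuLi (1.05 equiv), THF, −78 °C; 16 (1.2 equiv), −78 °C; 1 M HCl
Reagents that add atoms: none
Why: Bromine–lithium exchange followed by Weinreb ketone synthesis should give the chloromethyl ketone, because the chelated tetrahedral adduct resists over-addition and the C–Cl bond is inert to the aryllithium at −78 °C.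

Step 8
Reactants: 18 2-chloro-1-[2,2-dimethyl-8-(3-methylbut-2-en-1-yl)-2H-chromen-6-yl]ethan-1-one
Product: 19 (1R)-2-chloro-1-[2,2-dimethyl-8-(3-methylbut-2-en-1-yl)-2H-chromen-6-yl]ethan-1-ol
Conditions: RuCl[(S,S)-TsDPEN](p-cymene) (1 mol%), HCO2H/Et3N (5:2), EtOAc, rt
Reagents that add atoms: none
Why: Noyori–Ikariya asymmetric transfer hydrogenation of an aryl chloromethyl ketone sets the only stereocentre: the (S,S)-catalyst delivers hydride to the carbonyl face that gives (S)-1-arylethanols from acetophenones, which is the R carbinol here because CH2Cl outranks the aryl group, and the outer-sphere hydride transfer leaves the three C=C bonds untouched.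

Step 9
Reactants: 19 (1R)-2-chloro-1-[2,2-dimethyl-8-(3-methylbut-2-en-1-yl)-2H-chromen-6-yl]ethan-1-ol
Product: 20 (1R)-1-[2,2-dimethyl-8-(3-methylbut-2-en-1-yl)-2H-chromen-6-yl]-2-iodoethan-1-ol
Conditions: NaI (5 equiv), NaHCO3 (0.2 equiv), acetone, reflux, dark
Reagents that add atoms: sodium iodide, [Na+].[I-]
Why: Finkelstein reaction: SN2 exchange of chloride for iodide at the primary carbon, driven by precipitation of NaCl in acetone, should give the iodohydrin without touching the carbinol stereocentre, and the bicarbonate buffer suppresses acid-induced ionisation of the electron-rich benzylic alcohol.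

Step 10
Reactants: 20 (1R)-1-[2,2-dimethyl-8-(3-methylbut-2-en-1-yl)-2H-chromen-6-yl]-2-iodoethan-1-ol, 6 methyl 2-fluoro-4,6-bis(methoxymethoxy)benzoate
Product: 23 (2S)-2-[2,2-dimethyl-8-(3-methylbut-2-en-1-yl)-2H-chromen-6-yl]-5,7-bis(methoxymethoxy)-2,3-dihydro-4H-chromen-4-one, via dianion 21 (not isolated), via lithium aldolate 22 (not isolated)
Conditions: MeLi (1.0 equiv), Et2O, −78 °C; t-BuLi (2.05 equiv), pentane/Et2O, −78 °C; cannulated into 6 (1.2 equiv), THF, −78 °C; DMPU, −78 to 0 °C; AcOH, 0 °C
Reagents that add atoms: none
Why: Proposed new method: after O-deprotonation by MeLi, iodine–lithium exchange with t-BuLi should give the β-oxido alkyllithium 21, in which C3 and O1 are both nucleophilic and β-elimination is slow at −78 °C because Li2O is a very poor leaving group; the carbanion adds to the ester carbonyl of 6 and loss of LiOMe gives the aryl ketone 22 (bond C3–C4), whose alkoxide then displaces fluoride at C8a by addition–elimination (bond O1–C8a), a formal [3+3] annulation of a 1,3-dinucleophile with a 1,3-dielectrophile. The closest known reaction types are the trapping of β-oxido organolithiums with carbonyl electrophiles, the acylation of organolithiums by esters, and the intramolecular SNAr of oxygen nucleophiles on 2-fluoroaryl ketones used to make chromones. Ring C closes in a 6-endo-trig addition–elimination at C8a, a vinylogous acyl substitution through a Meisenheimer enolate delocalised onto the C4 carbonyl. No stereocentre is formed: C2 is the carbinol carbon set in step 8, none of its bonds is broken, and the configuration is carried over with retention (2S by CIP once C3 bears the ketone). The step needs C-acylation instead of O-acylation, mono-addition, ring closure faster than retro-aldol cleavage or dehydration of 22, and no base-induced reopening of ring C; these are addressed by the far higher nucleophilicity of the carbanion, inverse addition to a hindered 2,6-disubstituted benzoate at −78 °C, the fluorine being ortho to the new ketone and meta to both acetal oxygens (so that their lone pairs do not deactivate C8a), the lithium counter-ion, and an acetic acid quench at 0 °C.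

Step 11
Reactants: 23 (2S)-2-[2,2-dimethyl-8-(3-methylbut-2-en-1-yl)-2H-chromen-6-yl]-5,7-bis(methoxymethoxy)-2,3-dihydro-4H-chromen-4-one
Product: 24 (2S)-5,7-dihydroxy-2-[2,2-dimethyl-8-(3-methylbut-2-en-1-yl)-2H-chromen-6-yl]-2,3-dihydro-4H-chromen-4-one
Conditions: 3 M HCl, MeOH, 40 °C
Reagents that add atoms: none
Why: Acid-catalysed acetal exchange with methanol (MOM ether cleavage) should free the C5 and C7 hydroxyl groups, flavanones do not open or epimerise at C2 under mild acid, and ring B has no free phenol beside the prenyl group that could cyclise onto it.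

**Compound list**
1 | 5-fluorobenzene-1,3-diol | Oc1cc(O)cc(F)c1 | starting material
2 | 1-fluoro-3,5-bis(methoxymethoxy)benzene | COCOc1cc(F)cc(OCOC)c1 | intermediate
3 | 2-bromo-1-fluoro-3,5-bis(methoxymethoxy)benzene | COCOc1cc(F)c(Br)c(OCOC)c1 | intermediate
4 | methyl chloroformate | COC(Cl)=O | starting material
5 | [2-fluoro-4,6-bis(methoxymethoxy)phenyl]lithium | [Li]c1c(F)cc(OCOC)cc1OCOC | intermediate
6 | methyl 2-fluoro-4,6-bis(methoxymethoxy)benzoate | COC(=O)c1c(F)cc(OCOC)cc1OCOC | intermediate
7 | 4-bromo-2-iodophenol | Oc1ccc(Br)cc1I | starting material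
8 | 3-chloro-3-methylbut-1-yne | C#CC(C)(C)Cl | starting material
9 | 4-bromo-2-iodo-1-[(2-methylbut-3-yn-2-yl)oxy]benzene | C#CC(C)(C)Oc1ccc(Br)cc1I | intermediate
10 | 4-bromo-2-iodo-6-(3-methylbuta-1,2-dien-1-yl)phenol | CC(C)=C=Cc1cc(Br)cc(I)c1O | intermediate
11 | 6-bromo-8-iodo-2,2-dimethyl-2H-chromene | Ic1cc(Br)cc2c1OC(C)(C)C=C2 | intermediate
12 | 1-bromo-3-methylbut-2-ene (prenyl bromide) | CC(C)=CCBr | starting material
13 | (6-bromo-2,2-dimethyl-2H-chromen-8-yl)lithium | [Li]c1cc(Br)cc2c1OC(C)(C)C=C2 | intermediate
14 | (6-bromo-2,2-dimethyl-2H-chromen-8-yl)copper | [Cu]c1cc(Br)cc2c1OC(C)(C)C=C2 | intermediate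
15 | 6-bromo-2,2-dimethyl-8-(3-methylbut-2-en-1-yl)-2H-chromene | CC(C)=CCc1cc(Br)cc2c1OC(C)(C)C=C2 | intermediate
16 | 2-chloro-N-methoxy-N-methylacetamide | CON(C)C(=O)CCl | starting material
17 | [2,2-dimethyl-8-(3-methylbut-2-en-1-yl)-2H-chromen-6-yl]lithium | CC(C)=CCc1cc([Li])cc2c1OC(C)(C)C=C2 | intermediate
18 | 2-chloro-1-[2,2-dimethyl-8-(3-methylbut-2-en-1-yl)-2H-chromen-6-yl]ethan-1-one | CC(C)=CCc1cc(C(=O)CCl)cc2c1OC(C)(C)C=C2 | intermediate
19 | (1R)-2-chloro-1-[2,2-dimethyl-8-(3-methylbut-2-en-1-yl)-2H-chromen-6-yl]ethan-1-ol | CC(C)=CCc1cc([C@@H](O)CCl)cc2c1OC(C)(C)C=C2 | intermediate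
20 | (1R)-1-[2,2-dimethyl-8-(3-methylbut-2-en-1-yl)-2H-chromen-6-yl]-2-iodoethan-1-ol | CC(C)=CCc1cc([C@@H](O)CI)cc2c1OC(C)(C)C=C2 | intermediate
21 | lithium (1S)-1-[2,2-dimethyl-8-(3-methylbut-2-en-1-yl)-2H-chromen-6-yl]-2-lithioethan-1-olate (dianion; same spatial arrangement as 20) | CC(C)=CCc1cc([C@@H](O[Li])C[Li])cc2c1OC(C)(C)C=C2 | intermediate
22 | lithium (1S)-1-[2,2-dimethyl-8-(3-methylbut-2-en-1-yl)-2H-chromen-6-yl]-3-[2-fluoro-4,6-bis(methoxymethoxy)phenyl]-3-oxopropan-1-olate (lithium aldolate) | CC(C)=CCc1cc([C@@H](O[Li])CC(=O)c3c(F)cc(OCOC)cc3OCOC)cc2c1OC(C)(C)C=C2 | intermediate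
23 | (2S)-2-[2,2-dimethyl-8-(3-methylbut-2-en-1-yl)-2H-chromen-6-yl]-5,7-bis(methoxymethoxy)-2,3-dihydro-4H-chromen-4-one | CC(C)=CCc1cc([C@@H]2CC(=O)c3c(OCOC)cc(OCOC)cc3O2)cc2c1OC(C)(C)C=C2 | intermediate
24 | (2S)-5,7-dihydroxy-2-[2,2-dimethyl-8-(3-methylbut-2-en-1-yl)-2H-chromen-6-yl]-2,3-dihydro-4H-chromen-4-one | CC(C)=CCc1cc([C@@H]2CC(=O)c3c(O)cc(O)cc3O2)cc2c1OC(C)(C)C=C2 | target

**Count**
Total steps: 11. Longest linear sequence: 8 steps (steps 4 to 11, from 7); the ring A ester 6 is made in 3 steps and enters at step 10.

**Steps most likely to fail**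

Step 10 (new cascade). What may go wrong:
- over-addition of the organolithium to the ketone;
- retro-aldol cleavage or dehydration of the aldolate before ring closure;
- base-induced opening of ring C with loss of configuration at C2.

Fallback with known chemistry, setting out from 15 and coming back at 23. Bromine–lithium exchange on 15 (n-BuLi, THF, −78 °C) and quenching with B(OiPr)3, then dilute acid, should give [2,2-dimethyl-8-(3-methylbut-2-en-1-yl)-2H-chromen-6-yl]boronic acid F1. Commercial 5,7-dihydroxy-4H-chromen-4-one would be protected (NaH, MOMCl, DMF) as 5,7-bis(methoxymethoxy)-4H-chromen-4-one F2. Rhodium-catalysed asymmetric 1,4-addition of F1 to F2 ([Rh(OH)(cod)]2, an electron-poor chiral bisphosphine of the MeO-BIPHEP family, toluene/H2O, rt) should give 23 directly. The ligand enantiomer is the one that gives the 2S adduct, to be fixed on a model chromone. C2 is then set by the ligand in the aryl transfer, and steps 7 to 9 are not needed.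

Step 6. What may go wrong:
- incomplete discrimination between iodine and bromine in the exchange;
- butylation of the aryl metal by the 1-iodobutane formed;
- attack at the tertiary end of the allyl unit, giving the reverse-prenyl isomer.

Fallback setting out from 11 and coming back at 15: Stille coupling of 11 with tributyl(3-methylbut-2-en-1-yl)stannane (Pd(PPh3)4, zerovalent palladium, DMF, 80 °C). Oxidative addition should take place at the C–I bond only, and coupling at the primary allyl carbon should give the linear prenyl group. No compound outside the list is made (F0).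

Step 9. What may go wrong:
- sluggish halide exchange on the chlorohydrin;
- ionisation of the electron-rich benzylic carbinol, or closure to the epoxide, on prolonged heating, with erosion of enantiopurity.

Fallback setting out from 19 and coming back at dianion 21 inside step 10: O-deprotonation of 19 (n-BuLi, THF, −78 °C) followed by reductive lithiation of the C–Cl bond with lithium 4,4'-di-tert-butylbiphenylide (2.1 equiv, −78 °C). This is the established way to make β-oxido organolithiums from chlorohydrins. No compound outside the list is made (F0).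

**Further compounds**
F1 | step 10 | [2,2-dimethyl-8-(3-methylbut-2-en-1-yl)-2H-chromen-6-yl]boronic acid | CC(C)=CCc1cc(B(O)O)cc2c1OC(C)(C)C=C2
F2 | step 10 | 5,7-bis(methoxymethoxy)-4H-chromen-4-one | O=c1ccoc2cc(OCOC)cc(OCOC)c12
F0 | step 6 | none | none
F0 | step 9 | none | none
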